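Ring atoms are labelled as follows. Ring A: A1 (OMe), A2 (H), A3 (Me), A4 (acyl carbon), A5 (ether O), A6 (OH). Ring B: B1 (ether O), B2 (ester O), B3 (Me), B4 (OH), B5 (lactone C=O), B6 (lactol carbon). Compounds are numbered 1–19 in the order in which they appear in the steps: 7 is the ring B hydroquinone pseudoester, 11 the ring A bromo aldehyde, 13 the key-step precursor, 14 the spiro dienone, 15 the key-step product and 19 the target.

## Analysis of the target

The target is a depsidone. Rings A and B are joined by a diaryl ether (A5–O–B1) and by an aryl ester (A4–C(=O)–O–B2), which together close the seven-membered ring D. Ring A carries a methoxy group at A1, a methyl group at A3 and a free phenol at A6. Ring B is hexasubstituted: methyl at B3, phenol at B4, and a fused γ-lactol (ring C, a 3-hydroxyphthalide) with its carbonyl on B5 and its hemiacetal carbon on B6. That hemiacetal carbon is the only stereocentre and is R (ring O > OH > B6 > H). It is the closed form of a formyl acid and can epimerise by ring opening, so it has to be set at the very end. The aryl ester of ring D is sensitive to hydroxide and hard nucleophiles, the lactol is a masked aldehyde, and both phenols are oxidisable. The difficulty is the hexasubstituted ring B, the doubly ortho-flanked ether and ester linkages, and the labile stereocentre. The strategy rests on the oxygen pattern of ring B: B1 and B4 are para (a hydroquinone) and the ester oxygen on B2 is next to B1. A quinol ester formed at B1 can therefore pass its acyloxy group to B2, and B2 can enter the synthesis as a C–H.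

## Retrosynthetic reasoning

19 to 17. The lactol configuration is disconnected first because it cannot survive any later operation. Racemic lactol 17 is converted to the R acetate 18 by an enzymatic dynamic kinetic acetylation, in which ring–chain tautomerism racemises the slow enantiomer. The acetate is then removed by acyl–oxygen cleavage, which does not touch the C–O bond of the stereocentre.

17 to 15. Two protecting groups are removed: the methyl acetal on the lactol (16 to 17) and the benzyl ether on A6 (15 to 16). The benzyl ether goes first, while the lactol is still locked as its acetal, so that hydrogenation conditions never meet the aldehyde tautomer. The acetal is then opened with aqueous acid, which the ring D ester tolerates far better than base.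

15 to 13 (key disconnection). The B2–O ester bond is cut and replaced by B2–H, giving the diaryl ether acid 13 with a free B4 phenol. This is the only bond of ring D that can be made by oxidation instead of condensation. Ring B then needs no oxygen at B2, no third protecting group and no separate lactonisation. In the forward direction the B4 phenol is dearomatised, the A4 acid is captured at B1 to give spiro dienone 14, and the acyloxy oxygen is shifted from B1 to B2 with rearomatisation.

13 to 7 and 11. The diaryl ether A5–O(B1) is cut to the ring B phenol 7 and the ring A bromide 11, joined by copper-mediated etherification to 12. A4 is carried as an aldehyde and oxidised afterwards (12 to 13). An A4 ester would sit between two ortho substituents, and the saponification needed to cleave it would open the pseudoester. The B4 phenol of 7 is left free: it is hydrogen-bonded to the lactone carbonyl and flanked on both sides, so the coupling should take the other phenol, and no unmasking step is needed before the key step.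

7 to 1. Ring C is cut at B5–C(=O). The hydroquinone dimethyl ether 1 is formylated at the future B6 to give 2. The masked aldehyde and the B4 methoxy group then direct lithiation to B5, and carboxylation gives lactol 5. Cleavage of both methyl ethers and acetalisation of the lactol give 7 in one flask.

11 to 8. Ring A needs a halogen, not an oxygen, at A5, so it is taken from cresol 8, which has oxygen only at A1 and A6. Bromination ortho to the free phenol gives 9, benzylation gives 10, and formylation para to the methoxy group gives 11.

## Alternatives that were turned down

Alternative 1: Ring B is built from acyclic pieces by cutting B1–B6 and B4–B5. The silyloxyfuran A2 and the ynoate A3 would combine by [4+2] cycloaddition, and opening of the oxa bridge would give the hexasubstituted benzoate A1 with all six substituents in place. In its favour, the free B1 phenol, the B2 benzyl ether and the B4 silyl ether are differentiated from the outset, so the chemoselectivity question of step 7 does not arise; on this point it is stronger than the chosen route. Ring D would then be closed by a conventional lactonisation. Against it, A2 is a sensitive, fully substituted diene that itself needs several steps, and the regiochemistry depends only on electronic matching with an alkyne substituted at both ends. Ring D still needs a coupling, a deprotection and a lactonisation, with three orthogonal protecting groups to carry. The chosen route gives up the programmed ring B in return for a ring B made in three steps from a commodity hydroquinone ether, and has no B2 oxygen to install or protect.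

Alternative 2: The A3–CH3 and A4–CO2H bonds are cut on a complete diaryl ether. Iodine–magnesium exchange at A4 of the iodo tosylate A5 and loss of the A3 tosylate would give the A3–A4 aryne; MeMgCl would add at A3 and CO2 would trap the A4 arylmagnesium, giving the seco acid A4. The regiochemistry is well founded, since the oxygen on A5 steers the nucleophile to the distal aryne carbon, and the free acid is obtained directly without an oxidation step. For this target, however, the methyl and carboxyl groups of ring A are not the problem: the cresol 8 already carries the methyl group, and one formylation places the carbon at A4. The aryne route would also take an aryl iodide and a tosylate through the ether coupling, would run organomagnesium chemistry late on a substrate with an ester and an acetal, and still needs a fully oxygenated ring B and a separate lactonisation. It is safer than the chosen route only in that ring D closes by known esterification, and it is much longer.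

Alternative 3: The B6–C(=O) bond of ring C is cut on the finished depsidone. Pd(OAc)2 with Ag2CO3 under CO would palladate B6–H of the acid A7 under direction of the B5 carboxylate and insert CO, closing ring C as the cyclic anhydride A6. It speaks for this route that ring B stays pentasubstituted until late and that anhydride formation from benzoic acids is a known reaction type. Against it, the anhydride must then be reduced at the B6 carbonyl only, in the presence of the B5 carbonyl and the ring D ester, and nothing in the structure clearly differentiates the two anhydride carbonyls. The depsidone would also have to survive silver carbonate, CO and heat. The chosen route avoids the regioselective reduction entirely, because B5 and B6 enter at their final oxidation levels in step 2. Alternative 3 is comparable in step count but places two uncertain steps at the end.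

Key step: step 9

Assumption: the lactol carbon is taken to be configurationally labile through the ring-opened formyl acid, so the R configuration is set in the last two steps and the free lactol is handled cold, neutral and without amine.

## Route

Step 1
Reactants: 1 2,5-dimethoxytoluene (1,4-dimethoxy-2-methylbenzene)
Product: 2 2,5-dimethoxy-4-methylbenzaldehyde
Conditions: Cl2CHOMe, TiCl4, CH2Cl2, 0 °C; H2O
Reagents that add atoms: dichloromethyl methyl ether, COC(Cl)Cl; water, O
Why: Rieche formylation; the position para to the methyl group and ortho to a methoxy group (the future B6) is the most activated and least hindered open site, so the formyl carbon should enter there.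

Step 2
Reactants: 2 2,5-dimethoxy-4-methylbenzaldehyde
Product: 5 3-hydroxy-4,7-dimethoxy-6-methyl-2-benzofuran-1(3H)-one (racemic lactol), via lithium α-amino alkoxide 3 (not isolated), via ortho-lithiated amino alkoxide 4 (not isolated)
Conditions: Me2NCH2CH2NHMe, n-BuLi, THF, −20 °C; 2; n-BuLi (3 equiv), −20 °C; CO2, −78 °C → rt; 2 M HCl
Reagents that add atoms: carbon dioxide, O=C=O
Why: Directed ortho-metalation with in situ protection of the aldehyde: the lithium amide adds to the formyl group to give 3, whose chelating side arm and the B4 methoxy group together direct n-BuLi to B5, the only ring C–H ortho to the masked aldehyde; carboxylation of 4 and acidic work-up release the formyl acid, which closes to lactol 5 (the new stereocentre is racemic and of no consequence).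

Step 3
Reactants: 5 3-hydroxy-4,7-dimethoxy-6-methyl-2-benzofuran-1(3H)-one
Product: 7 4,7-dihydroxy-3-methoxy-6-methyl-2-benzofuran-1(3H)-one (racemic methyl pseudoester), via 3,4,7-trihydroxy-6-methylphthalide 6 (not isolated)
Conditions: BBr3, CH2Cl2, −78 °C → rt; then MeOH, 50 °C
Reagents that add atoms: methanol, CO
Why: Lewis-acid cleavage of both aryl methyl ethers gives the boron-bound triol 6; the methanol quench liberates HBr, which catalyses acetalisation of the lactol to the cyclic methyl pseudoester, the form favoured for 2-formylbenzoic acids, while the phenols are not alkylated.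

Step 4
Reactants: 8 creosol (2-methoxy-4-methylphenol)
Product: 9 2-bromo-6-methoxy-4-methylphenol
Conditions: Br2, CH2Cl2, 0 °C
Reagents that add atoms: bromine, BrBr
Why: Electrophilic aromatic bromination; the free hydroxyl is the strongest director and its para position is blocked by the methyl group, so bromine should enter ortho to it, at the future A5.

Step 5
Reactants: 9 2-bromo-6-methoxy-4-methylphenol
Product: 10 2-(benzyloxy)-1-bromo-3-methoxy-5-methylbenzene
Conditions: BnBr, K2CO3, DMF, 50 °C
Reagents that add atoms: benzyl bromide, BrCc1ccccc1
Why: Williamson ether synthesis on the phenoxide; the benzyl group masks A6 through the coupling and the oxidative key step and is removable later under neutral conditions.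

Step 6
Reactants: 10 2-(benzyloxy)-1-bromo-3-methoxy-5-methylbenzene
Product: 11 3-(benzyloxy)-2-bromo-4-methoxy-6-methylbenzaldehyde
Conditions: Cl2CHOMe, TiCl4, CH2Cl2, −78 → 0 °C; H2O
Reagents that add atoms: dichloromethyl methyl ether, COC(Cl)Cl; water, O
Why: Rieche formylation; the A1 methoxy group is the only oxygen substituent able to lie in the ring plane and directs para to A4, which is also activated by the ortho methyl group, whereas the twisted benzyloxy group between bromine and methoxy directs only to occupied positions; the low temperature is chosen to spare the benzyl ether.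

Step 7
Reactants: 7 4,7-dihydroxy-3-methoxy-6-methyl-2-benzofuran-1(3H)-one; 11 3-(benzyloxy)-2-bromo-4-methoxy-6-methylbenzaldehyde
Product: 12 3-(benzyloxy)-2-[(7-hydroxy-3-methoxy-6-methyl-1-oxo-1,3-dihydro-2-benzofuran-4-yl)oxy]-4-methoxy-6-methylbenzaldehyde (racemic at the acetal carbon)
Conditions: CuI (20 mol %), N,N-dimethylglycine, Cs2CO3, dioxane, 90 °C, argon
Reagents that add atoms: none
Why: Ullmann-type diaryl ether synthesis; the bromide of 11 is activated by the ortho formyl group, and of the two phenols of 7 only B1–OH is an ordinary phenol, B4–OH being hydrogen-bonded to the lactone carbonyl and flanked on both sides, so arylation should occur at B1; exclusion of air protects the hydroquinone.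

Step 8
Reactants: 12 the diaryl ether aldehyde
Product: 13 3-(benzyloxy)-2-[(7-hydroxy-3-methoxy-6-methyl-1-oxo-1,3-dihydro-2-benzofuran-4-yl)oxy]-4-methoxy-6-methylbenzoic acid (racemic at the acetal carbon)
Conditions: NaClO2, NaH2PO4, 2-methyl-2-butene, t-BuOH–THF–H2O, 0 °C → rt
Reagents that add atoms: sodium chlorite, [Na+].[O-]Cl=O
Why: Pinnick oxidation; chlorous acid oxidises even a doubly ortho-substituted aldehyde, the alkene scavenges HOCl so that the phenol and the anisole ring are not chlorinated, and the buffered medium leaves the methyl acetal and the benzyl ether intact.

Step 9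
Reactants: 13 the diaryl ether acid with B2–H and free B4 phenol
Product: 15 A6-benzyl depsidone methyl pseudoester with free B4 phenol (ring D closed through A5–O–B1 and A4–C(=O)–O–B2; racemic at the acetal carbon), via spiro dienone lactone 14 (not isolated)
Conditions: PhI(OAc)2 (1.1 equiv), (CF3)2CHOH–CH2Cl2, 0 °C; evaporation with toluene; BF3·OEt2 (0.3 equiv), CH2Cl2, −40 → 0 °C
Reagents that add atoms: none
Why: Proposed new method: ligand exchange of the B4 phenol at trivalent iodine and loss of PhI give an aryloxy-stabilised phenoxenium ion, whose para carbon B1 is captured by the A4 carboxylic acid in a 6-exo-trig closure to the spiro 1,3-benzodioxin-4-one dienone 14; the closest known reaction is the PhI(OAc)2 spirolactonisation of para-substituted phenols bearing a tethered acid. BF3·OEt2 then activates the cross-conjugated dienone, and the ester carbonyl oxygen adds to the β-carbon B2 (5-exo-trig) to form a dioxolan-2-ylium bridge across B1–B2. The B1–O bond of the bridge opens to the aryloxy-stabilised cation and loss of the B2 proton rearomatises ring B; the closest known reaction is the acid-promoted 1,2-acyloxy shift of para-quinol esters, a dienone–phenol rearrangement. The net result is an O–B2 bond at a former C–H and expansion of the six-membered spirolactone to the seven-membered ring D (A4, C=O, O, B2, B1, O, A5). No stereocentre is created: the spiro centre of 14 disappears on aromatisation and the acetal carbon stays racemic. The selectivity needed is the direction of migration, and it is secured because B6 carries carbon and cannot lose a proton, so a bridge to B6 can only revert and only the shift to B2 is productive. Intramolecular capture at B1 has to outrun external acetate, hence the non-nucleophilic fluoro alcohol and the removal of acetic acid before the Lewis acid is added. Ring A has no free phenol and no open position ortho to the ether oxygen, so it is neither oxidised nor able to trap the cation.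

Step 10
Reactants: 15 A6-benzyl depsidone methyl pseudoester
Product: 16 depsidone methyl pseudoester with free A6 and B4 phenols (racemic at the acetal carbon)
Conditions: H2 (1 atm), Pd/C, EtOAc, rt
Reagents that add atoms: none
Why: Hydrogenolysis of the aryl benzyl ether; it is run on the methyl acetal so that no aldehyde tautomer is exposed to hydrogen on palladium, and the diaryl ether, aryl ester and acetal C–O bonds should not be cleaved under these neutral conditions.

Step 11
Reactants: 16 depsidone methyl pseudoester
Product: 17 racemic lactol (the target constitution, both configurations at the hemiacetal carbon)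
Conditions: 2 M HCl–dioxane, 50 °C
Reagents that add atoms: water, O
Why: Acid-catalysed hydrolysis of the acetal through the phthalidyl oxocarbenium ion; acid is used because the ring D aryl ester tolerates aqueous acid far better than base, and the lactol forms as the racemate.

Step 12
Reactants: 17 racemic lactol
Product: 18 (R)-lactol acetate (acetoxy group on the hemiacetal carbon, R configuration)
Conditions: Pseudomonas cepacia lipase (immobilised), vinyl acetate, Et3N (cat.), 2-MeTHF, 30 °C
Reagents that add atoms: vinyl acetate, C=COC(C)=O
Why: Lipase-catalysed dynamic kinetic resolution by irreversible transesterification: the enzyme acetylates one lactol enantiomer while the other racemises through the ring-opened formyl acid, so all the material should funnel into one acetate; the configuration is controlled by the enzyme, and the empirical size rule for lipase acylation of secondary alcohols (fused aryl carbon large, ring oxygen medium) points to the R lactol as the fast-reacting one; any acetate formed at the hindered phenols is removed in step 13.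

Step 13
Reactants: 18 (R)-lactol acetate
Product: 19 the target, (R)-lactol
Conditions: Pseudomonas cepacia lipase (immobilised), n-BuOH, t-BuOMe, 5 °C; filtration, evaporation below 10 °C
Reagents that add atoms: none
Why: Lipase-catalysed alcoholysis cleaves the acyl–oxygen bond through an acyl enzyme, so the C–O bond at the stereocentre is untouched and the R configuration is retained; neutral, amine-free, cold conditions and a short contact time are chosen to keep ring–chain tautomerism slow, and the enantiopreference of the enzyme should further enrich the product.

## Compound list

1 | 2,5-dimethoxytoluene | COc1ccc(OC)c(C)c1 | starting material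
2 | 2,5-dimethoxy-4-methylbenzaldehyde | COc1cc(C)c(OC)cc1C=O | intermediate
3 | lithium α-amino alkoxide from 2 and lithium [2-(dimethylamino)ethyl](methyl)amide | [Li+].COc1cc(C)c(OC)cc1C([O-])N(C)CCN(C)C | intermediate
4 | ortho-lithiated amino alkoxide (lithium at B5) | [Li]c1c(OC)c(C)cc(OC)c1C(O[Li])N(C)CCN(C)C | intermediate
5 | 3-hydroxy-4,7-dimethoxy-6-methyl-2-benzofuran-1(3H)-one (racemic) | COc1cc(C)c(OC)c2C(=O)OC(O)c12 | intermediate
6 | 3,4,7-trihydroxy-6-methyl-2-benzofuran-1(3H)-one (racemic, boron-bound until the quench) | Cc1cc(O)c2C(O)OC(=O)c2c1O | intermediate
7 | 4,7-dihydroxy-3-methoxy-6-methyl-2-benzofuran-1(3H)-one (racemic) | COC1OC(=O)c2c(O)c(C)cc(O)c12 | intermediate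
8 | creosol (2-methoxy-4-methylphenol) | COc1cc(C)ccc1O | starting material
9 | 2-bromo-6-methoxy-4-methylphenol | COc1cc(C)cc(Br)c1O | intermediate
10 | 2-(benzyloxy)-1-bromo-3-methoxy-5-methylbenzene | COc1cc(C)cc(Br)c1OCc1ccccc1 | intermediate
11 | 3-(benzyloxy)-2-bromo-4-methoxy-6-methylbenzaldehyde | COc1cc(C)c(C=O)c(Br)c1OCc1ccccc1 | intermediate
12 | 3-(benzyloxy)-2-[(7-hydroxy-3-methoxy-6-methyl-1-oxo-1,3-dihydro-2-benzofuran-4-yl)oxy]-4-methoxy-6-methylbenzaldehyde (racemic) | COc1cc(C)c(C=O)c(Oc2cc(C)c(O)c3C(=O)OC(OC)c23)c1OCc1ccccc1 | intermediate
13 | 3-(benzyloxy)-2-[(7-hydroxy-3-methoxy-6-methyl-1-oxo-1,3-dihydro-2-benzofuran-4-yl)oxy]-4-methoxy-6-methylbenzoic acid (racemic) | COc1cc(C)c(C(=O)O)c(Oc2cc(C)c(O)c3C(=O)OC(OC)c23)c1OCc1ccccc1 | intermediate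
14 | spiro dienone: B1 is the spiro carbon shared by a 1,3-benzodioxin-4-one (ether O from A5, acyloxy O from A4) and the ring B cyclohexa-2,5-dien-4-one carrying the fused methoxybutenolide (diastereomer mixture, racemic) | COc1cc(C)c2c(c1OCc1ccccc1)OC1(OC2=O)C=C(C)C(=O)C2=C1C(OC)OC2=O | intermediate
15 | A6-benzyl depsidone methyl pseudoester with free B4 phenol (racemic) | COc1cc(C)c2c(c1OCc1ccccc1)Oc1c(c(C)c(O)c3c1C(OC)OC3=O)OC2=O | intermediate
16 | depsidone methyl pseudoester with free A6 and B4 phenols (racemic) | COc1cc(C)c2c(c1O)Oc1c(c(C)c(O)c3c1C(OC)OC3=O)OC2=O | intermediate
17 | racemic lactol | COc1cc(C)c2c(c1O)Oc1c(c(C)c(O)c3c1C(O)OC3=O)OC2=O | intermediate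
18 | (R)-lactol acetate | COc1cc(C)c2c(c1O)Oc1c(c(C)c(O)c3c1[C@H](OC(C)=O)OC3=O)OC2=O | intermediate
19 | target, (R)-lactol | COc1cc(C)c2c(c1O)Oc1c(c(C)c(O)c3c1[C@H](O)OC3=O)OC2=O | target

## Step count and least certain steps

Total: 13 steps. Longest linear sequence: 10 steps (from 1 through steps 1–3 and 7–13, or from 8 through steps 4–13).

Step 9 (key step, proposed new method). The phenoxenium ion may be captured by acetate or adventitious moisture instead of the hindered acid, and the resulting quinone ketal would fragment with loss of the diaryl ether. In the second stage the ketal may ionise with loss of the carboxylate instead of bridging to B2, again leading to hydrolysis on work-up. The fallback installs the B2 oxygen by known chemistry and closes ring D by a classical lactonisation. It sets out from 7 and 11 and returns at 16. Hydroquinone 7 is oxidised with Ag2O to the para-quinone F1. Thiele–Winter acetoxylation (Ac2O, BF3·OEt2) can add acetate only at B2, the single open position, and gives the triacetate F2. Methanolysis (HCl, MeOH) gives the triol F3 and resets the acetal as the methyl pseudoester. Monobenzylation (BnBr, NaHCO3, DMF) is expected at B2–OH, the phenol para to the lactone carbonyl and therefore the most acidic unchelated one, giving the B2 benzyl ether F4. Ullmann coupling with 11 at B1–OH as in step 7 gives the diaryl ether aldehyde F5, and chlorite oxidation gives the acid F6. Hydrogenolysis removes both benzyl ethers to the seco acid F7, and lactonisation of the A4 acid onto B2–OH (trifluoroacetic anhydride or a carbodiimide, high dilution) gives 16.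

Step 7. Arylation may not discriminate fully between the two phenols, the chelating hydroquinone may sequester copper, and the hydroquinone may be oxidised under basic conditions. The fallback replaces chemoselectivity by protection and also shields B4 during the chlorite oxidation. It sets out from 7 and returns at 13. Silylation (TBSCl, imidazole) at the unchelated B1–OH gives the silyl ether F8. Alkylation of the chelated B4–OH (MOMCl, NaH) gives the fully protected phthalide F9, and fluoride (TBAF, AcOH) frees B1–OH to give the phenol F10. Coupling with 11 gives the diaryl ether aldehyde F11, chlorite oxidation gives the acid F12, and HCl in MeOH removes the methoxymethyl group while keeping the methyl acetal, giving 13.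

Step 6. The Lewis acid may cleave the benzyl ether by chelation with the neighbouring methoxy group, and attack ortho instead of para to the methoxy group would give the regioisomeric aldehyde. The fallback fixes the regiochemistry by using the free phenol as director for bromination. It sets out from 8 and returns at 11. Acetylation (Ac2O, pyridine) gives the aryl acetate F13. Rieche formylation para to the methoxy group gives the formyl acetate F14, and methanolysis (K2CO3, MeOH) gives the hydroxy aldehyde F15. Bromination (Br2, AcOH), which can only go ortho to the free hydroxyl, gives the bromo hydroxy aldehyde F16, and benzylation (BnBr, K2CO3) gives 11.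

Step 12 (with step 13). The enzyme may not accept a lactol flanked by the diaryl ether, or may prefer the S lactol. Enantiomeric purity may also be lost through ring–chain tautomerism once the free lactol is released. The fallback replaces the enzyme by a small-molecule acyl-transfer catalyst. It sets out from 17 and returns at 19. Acylative dynamic kinetic resolution with a chiral isothiourea (benzotetramisole, the enantiomer chosen to deliver R), Ac2O and i-Pr2NEt should acetylate the lactol enantioselectively and both phenols as well, giving the (R)-triacetate F17. The lipase alcoholysis of step 13 then removes all three acetyl groups and gives 19.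

## Further compounds

F1 | step 9 | 3-methoxy-6-methyl-2-benzofuran-1,4,7(3H)-trione (racemic) | COC1OC(=O)C2=C1C(=O)C=C(C)C2=O
F2 | step 9 | 3-methoxy-6-methyl-1-oxo-1,3-dihydro-2-benzofuran-4,5,7-triyl triacetate (racemic) | COC1OC(=O)c2c(OC(C)=O)c(C)c(OC(C)=O)c(OC(C)=O)c12
F3 | step 9 | 4,5,7-trihydroxy-3-methoxy-6-methyl-2-benzofuran-1(3H)-one (racemic) | COC1OC(=O)c2c(O)c(C)c(O)c(O)c12
F4 | step 9 | 5-(benzyloxy)-4,7-dihydroxy-3-methoxy-6-methyl-2-benzofuran-1(3H)-one (racemic) | COC1OC(=O)c2c(O)c(C)c(OCc3ccccc3)c(O)c12
F5 | step 9 | 3-(benzyloxy)-2-{[5-(benzyloxy)-7-hydroxy-3-methoxy-6-methyl-1-oxo-1,3-dihydro-2-benzofuran-4-yl]oxy}-4-methoxy-6-methylbenzaldehyde (racemic) | COc1cc(C)c(C=O)c(Oc2c(OCc3ccccc3)c(C)c(O)c3C(=O)OC(OC)c23)c1OCc1ccccc1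
F6 | step 9 | 3-(benzyloxy)-2-{[5-(benzyloxy)-7-hydroxy-3-methoxy-6-methyl-1-oxo-1,3-dihydro-2-benzofuran-4-yl]oxy}-4-methoxy-6-methylbenzoic acid (racemic) | COc1cc(C)c(C(=O)O)c(Oc2c(OCc3ccccc3)c(C)c(O)c3C(=O)OC(OC)c23)c1OCc1ccccc1
F7 | step 9 | 2-[(5,7-dihydroxy-3-methoxy-6-methyl-1-oxo-1,3-dihydro-2-benzofuran-4-yl)oxy]-3-hydroxy-4-methoxy-6-methylbenzoic acid (racemic) | COc1cc(C)c(C(=O)O)c(Oc2c(O)c(C)c(O)c3C(=O)OC(OC)c23)c1O
F8 | step 7 | 4-[(tert-butyldimethylsilyl)oxy]-7-hydroxy-3-methoxy-6-methyl-2-benzofuran-1(3H)-one (racemic) | COC1OC(=O)c2c(O)c(C)cc(O[Si](C)(C)C(C)(C)C)c12
F9 | step 7 | 4-[(tert-butyldimethylsilyl)oxy]-3-methoxy-7-(methoxymethoxy)-6-methyl-2-benzofuran-1(3H)-one (racemic) | COCOc1c(C)cc(O[Si](C)(C)C(C)(C)C)c2C(OC)OC(=O)c12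
F10 | step 7 | 4-hydroxy-3-methoxy-7-(methoxymethoxy)-6-methyl-2-benzofuran-1(3H)-one (racemic) | COCOc1c(C)cc(O)c2C(OC)OC(=O)c12
F11 | step 7 | 3-(benzyloxy)-4-methoxy-2-{[3-methoxy-7-(methoxymethoxy)-6-methyl-1-oxo-1,3-dihydro-2-benzofuran-4-yl]oxy}-6-methylbenzaldehyde (racemic) | COCOc1c(C)cc(Oc2c(C=O)c(C)cc(OC)c2OCc2ccccc2)c2C(OC)OC(=O)c12
F12 | step 7 | 3-(benzyloxy)-4-methoxy-2-{[3-methoxy-7-(methoxymethoxy)-6-methyl-1-oxo-1,3-dihydro-2-benzofuran-4-yl]oxy}-6-methylbenzoic acid (racemic) | COCOc1c(C)cc(Oc2c(C(=O)O)c(C)cc(OC)c2OCc2ccccc2)c2C(OC)OC(=O)c12
F13 | step 6 | 2-methoxy-4-methylphenyl acetate | COc1cc(C)ccc1OC(C)=O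
F14 | step 6 | 5-formyl-2-methoxy-4-methylphenyl acetate | COc1cc(C)c(C=O)cc1OC(C)=O
F15 | step 6 | 5-hydroxy-4-methoxy-2-methylbenzaldehyde | COc1cc(C)c(C=O)cc1O
F16 | step 6 | 2-bromo-3-hydroxy-4-methoxy-6-methylbenzaldehyde | COc1cc(C)c(C=O)c(Br)c1O
F17 | step 12 | (R)-lactol acetate with both phenols acetylated (triacetate) | COc1cc(C)c2c(c1OC(C)=O)Oc1c(c(C)c(OC(C)=O)c3c1[C@H](OC(C)=O)OC3=O)OC2=O
A1 | alternative 1 | tert-butyl 4-(benzyloxy)-6-[(tert-butyldimethylsilyl)oxy]-2-(diethoxymethyl)-3-hydroxy-5-methylbenzoate | CC(C)(C)OC(=O)c1c(O[Si](C)(C)C(C)(C)C)c(C)c(OCc2ccccc2)c(O)c1C(OCC)OCC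
A2 | alternative 1 | 4-(benzyloxy)-2-[(tert-butyldimethylsilyl)oxy]-3-methylfuran | Cc1c(O[Si](C)(C)C(C)(C)C)occ1OCc1ccccc1
A3 | alternative 1 | tert-butyl 4,4-diethoxybut-2-ynoate | CCOC(OCC)C#CC(=O)OC(C)(C)C
A4 | alternative 2 | 2-aryloxy-6-methylbenzoic acid, seco-ring D, with ring A complete | COc1cc(C)c(C(=O)O)c(Oc2c(OCc3ccc(OC)cc3)c(C)c(OCc3ccccc3)c(C(=O)OC(C)(C)C)c2C(OC)OC)c1OCc1ccccc1
A5 | alternative 2 | diaryl ether with iodide at A4 and tosylate at A3 | COc1cc(OS(=O)(=O)c2ccc(C)cc2)c(I)c(Oc2c(OCc3ccc(OC)cc3)c(C)c(OCc3ccccc3)c(C(=O)OC(C)(C)C)c2C(OC)OC)c1OCc1ccccc1
A6 | alternative 3 | bis-benzyl depsidone B5,B6-dicarboxylic anhydride | COc1cc(C)c2c(c1OCc1ccccc1)Oc1c3C(=O)OC(=O)c3c(OCc3ccccc3)c(C)c1OC2=O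
A7 | alternative 3 | bis-benzyl depsidone B5-carboxylic acid with B6–H | COc1cc(C)c2c(c1OCc1ccccc1)Oc1cc(C(=O)O)c(OCc3ccccc3)c(C)c1OC2=O
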